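**Retrosynthetic overview**

- The target is one 31-membered lactone ring (ring O, carbonyl C1, CH2 groups C2–C30) with no stereocentre. The strategy rests on the chain dividing as C1–C9 / C10–C21 / C22–C30, where the central twelve carbons match a cyclododecene ring and each outer piece matches a C10 terminal olefin less its =CH2 carbon.
- Last disconnection: the C9–C10 and C21–C22 single bonds come from hydrogenation of a macrocyclic 9,21-diene.
- Key disconnection: C9=C10 and C21=C22 are formed by metathesis between dec-9-enyl dec-9-enoate and cyclododecene, with loss of ethylene.
- First disconnection: the ester C1–O bond, from dec-9-enoic acid and dec-9-en-1-ol.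
- Ring order: the twelve-membered carbocycle is opened and the only ring of the target, the 31-membered lactone, is closed in the same metathesis step.

Key step: step 2

Remark on the chemistry: commercial cyclododecene is an E/Z mixture and the two new alkenes will form as E/Z mixtures. This is accepted, because every isomer gives the same product on hydrogenation.

**Route**

Step 1
Reactants: 1 dec-9-enoic acid; 2 dec-9-en-1-ol
Product: 3 dec-9-enyl dec-9-enoate
Conditions: DCC (1.1 equiv), DMAP (0.1 equiv), CH2Cl2, 0 °C to rt
Reagents that add atoms: none
Why: Steglich esterification, in which the O-acylisourea is intercepted by DMAP and the acylpyridinium acylates the unhindered primary alcohol; the terminal alkenes are inert.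

Step 2
Reactants: 3 dec-9-enyl dec-9-enoate; 4 cyclododecene
Product: 6 oxacyclohentriaconta-10,22-dien-2-one as an E/Z mixture, via dec-9-enyl docosa-9,21-dienoate 5 (not isolated)
Conditions: second-generation Grubbs catalyst RuCl2(=CHPh)(PCy3)(H2IMes) (5 mol %), 1,4-benzoquinone (10 mol %), 4 (1.2 equiv), CH2Cl2 (5 mM in 3), 40 °C, argon sparge; ethyl vinyl ether quench
Reagents that add atoms: none
Why: The benzylidene initiates at a vinyl group of 3, the resulting alkylidene adds to the C=C of 4 by [2+2] cycloaddition, and cycloreversion of the ruthenacyclobutane opens the twelve-membered ring so that C10–C21 is spliced onto the chain (metal-free form: triene 5, written for reaction at the acyl-side vinyl group; the other terminus leads to the same ring). The chain-end alkylidene then engages the remaining vinyl group intramolecularly and a second ruthenacyclobutane collapses to the 31-membered ring, so that C9=C10 and C21=C22 are the two new skeletal bonds and ethylene is the only by-product. The closest known reaction type is ring-expansion metathesis, the ring-opening, cross and ring-closing metathesis cascade that inserts a cycloalkene into an acyclic diene. The ring closes end to end by ring-closing metathesis of a strain-free 31-atom chain, no stereocentre is created, and the geometry of the two new alkenes is left uncontrolled because both are saturated in step 3. The selectivity needed is insertion of exactly one unit of 4, against direct closure of 3 to the 19-membered lactone and against double insertion to the 43-membered ring; the three olefins are of like reactivity, so the substrate offers only a thermodynamic bias (relief of the modest strain of 4 favours insertion, dilution disfavours the larger ring), and the outcome is steered by near-equimolar stoichiometry, millimolar dilution and full reversibility under this catalyst. 1,4-Benzoquinone should suppress ruthenium hydride olefin migration that would delete CH2 units, and the lactones differ in their number of C=C bonds (one, two, three), which should allow separation on AgNO3-impregnated silica.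

Step 3
Reactants: 6 oxacyclohentriaconta-10,22-dien-2-one
Product: 7 oxacyclohentriacontan-2-one (triacontan-30-olide), the target
Conditions: H2 (1 atm), Pd/C (10 wt % Pd), EtOAc/THF, 25–40 °C
Reagents that add atoms: none
Why: Heterogeneous catalytic hydrogenation saturates both disubstituted alkenes whatever their geometry or position, while the lactone, which has no allylic or benzylic C–O bond, is untouched.

**Compound list**

1 | dec-9-enoic acid | OC(=O)CCCCCCCC=C | starting material
2 | dec-9-en-1-ol | OCCCCCCCCC=C | starting material
3 | dec-9-enyl dec-9-enoate | C=CCCCCCCCC(=O)OCCCCCCCCC=C | intermediate
4 | cyclododecene (commercial E/Z mixture) | C1CCCCCCCCCC=C1 | starting material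
5 | dec-9-enyl docosa-9,21-dienoate (not isolated; internal alkene of either geometry) | C=CCCCCCCCCCCC=CCCCCCCCC(=O)OCCCCCCCCC=C | intermediate
6 | oxacyclohentriaconta-10,22-dien-2-one (E/Z mixture at both alkenes) | O=C1CCCCCCCC=CCCCCCCCCCCC=CCCCCCCCCO1 | intermediate
7 | oxacyclohentriacontan-2-one | O=C1CCCCCCCCCCCCCCCCCCCCCCCCCCCCCO1 | target

**Step count**

Total steps: 3. Longest linear sequence: 3 steps (1 or 2 → 3 → 6 → 7).

**Steps most likely to fail**

Step 2 (highest risk). The ester unit may partition among ring sizes: closure without insertion, double insertion, or open-chain oligomerisation. Olefin migration may also shorten the chain by CH2 units. Off-size lactones and cyclododecene oligomers could be returned to the same conditions, since all are interconvertible by metathesis, but the fallback changes the approach. It fixes the ring size with a single acyclic diene and no cycloalkene partner, taking the twelve carbons from 1,12-dibromododecane instead of 4. It sets out from 2, with 1 as the acid partner, and comes back to the route at 7. Alcohol 2 would be converted by an Appel reaction (CBr4, PPh3, CH2Cl2, 0 °C) into 10-bromodec-1-ene F1. Its Grignard reagent dec-9-enylmagnesium bromide F2 (Mg, THF) would be coupled with an excess of 1,12-dibromododecane (BrCCCCCCCCCCCCBr) under Li2CuCl4 catalysis (THF, −10 °C, Kochi-type alkyl–alkyl coupling) to give 22-bromodocos-1-ene F3, the excess dibromide being recovered. Alkylation of the cesium salt of 1 with F3 (Cs2CO3, DMF, 60 °C) would give docos-21-enyl dec-9-enoate F4. Ring-closing metathesis of F4 (second-generation Grubbs catalyst RuCl2(=CHPh)(PCy3)(H2IMes), 1,4-benzoquinone, CH2Cl2, 2 mM, 40 °C) can give only oxacyclohentriacont-10-en-2-one F5 or separable oligomers. Hydrogenation of F5 under the conditions of step 3 would give 7.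

Step 3. Saturation may stall because ruthenium or phosphine residues poison the palladium surface, or because the waxy macrolide is poorly soluble. The fallback sets out from 6 and comes back at 7 by a metal-free reduction. Diimide F6 would be generated in the flask from p-toluenesulfonyl hydrazide and NaOAc (DME/H2O, reflux, hydrazide added in portions). It transfers two hydrogens to each C=C by a concerted syn addition with loss of N2 and leaves the lactone untouched.

Step 1. The O-acylisourea may rearrange to the unreactive N-acylurea, and the urea by-product may be carried into the metathesis step. The fallback sets out from 1 and comes back at 3 through an acyl chloride. Acid 1 would be treated with oxalyl chloride and catalytic DMF (CH2Cl2, 0 °C to rt) to give dec-9-enoyl chloride F7. F7 would then acylate 2 in the presence of Et3N (CH2Cl2, 0 °C) to give 3.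

**Further compounds**

F1 | step 2 | 10-bromodec-1-ene | C=CCCCCCCCCBr
F2 | step 2 | dec-9-enylmagnesium bromide | C=CCCCCCCCC[Mg]Br
F3 | step 2 | 22-bromodocos-1-ene | C=CCCCCCCCCCCCCCCCCCCCCBr
F4 | step 2 | docos-21-enyl dec-9-enoate | C=CCCCCCCCC(=O)OCCCCCCCCCCCCCCCCCCCCC=C
F5 | step 2 | oxacyclohentriacont-10-en-2-one (E/Z mixture) | O=C1CCCCCCCC=CCCCCCCCCCCCCCCCCCCCCO1
F6 | step 3 | diimide | N=N
F7 | step 1 | dec-9-enoyl chloride | C=CCCCCCCCC(Cl)=O
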